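## The problem

Target 28 is a daucane triester built on a hydroazulene: a cyclopentane (C1, C2, C3, C3a, C8a, azulene numbering) trans-fused to a cycloheptene (C3a, C4 to C8, C8a), with the angular methyl on quaternary C8a defining the β face and the C3a hydrogen on the α face. Six stereocentres (C1, C3, C3a, C4, C8, C8a) surround the fusion bond; quaternary C8a and the tertiary carbinol C3 cannot be repaired later, so they must be set early, and the β hydroxyl on C3 is the one group placed to pass information on to C3a, C1 and a side chain on C3a. The acyloxy groups at C1, C4 and C8 are all α; at C1 and C8, both bonded to C8a, this puts hydrogen syn to the angular methyl, the opposite of what an unassisted hydride reduction of the ketones should give, so each needs internal delivery or an inversion. The four oxygens must end up as two acetates, one 3,4-dimethoxybenzoate and one free tertiary alcohol, which fixes the order of acylations. The C8 acetate is allylic and neopentylic, the C4 ester is homoallylic and the tertiary alcohol can eliminate, so strong acid or base late in the route invites ionisation, retro-aldol cleavage or vinylogous β-elimination. The enabling feature is that C7, the only alkene CH of the seven-membered ring, lies between the methyl-bearing alkene carbon C6 and the oxygenated C8, which is bonded to the non-enolisable C8a; excising C7 leaves a six-membered ketone (a trans-hydrindanone, indane numbering, whose C7 and C7a become C8 and C8a) that can form only one enol ether, so one carbon can be inserted at exactly this place.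

## Retrosynthesis

End game, C8–O. After re-masking the tertiary alcohol of 28 as silyl ether 27, the C8–O bond of the allylic acetate is cut. An 8α-alcohol made by β-face reduction of enone 24 is set aside because that face is screened by the angular methyl on the neighbouring carbon. The 8β-alcohol 25, expected from attack anti to the methyl, is chosen instead, and the acetate comes from acetic acid 26 with inversion. This costs no step compared with reduction plus acetylation and asks only that an activated allylic alcohol is displaced on its open α face.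

Key disconnection, C6–C7 and C7–C8. In enone 24 both ring bonds of C7 are cut and C7 is returned to diiodomethane 21; what remains is silyl enol ether 20 of a trans-hydrindanone in which the former C6 and C8 are bonded directly. Removing a different ring carbon would destroy the C4 stereocentre, and a carbonyl homologation that lets either α-carbon migrate is not regioselective. Here the quaternary C7a allows one enol ether only, and the methyl on C6 makes the internal cyclopropane bond the one that breaks. The precursor has a six-membered ring in a rigid, well-understood framework. The forward step must cyclopropanate a tetrasubstituted enol ether and open the adduct oxidatively while three ester or silyl ether groups survive.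

Staging of the oxygen functions. Enol ether 20 comes from ketone 19, 19 from alcohol 17 and acetic anhydride 18, 17 from diketone 16, and 16 from hydroxy diketone 14 and 3,4-dimethoxybenzoyl chloride 15. The aroyl group goes on while C4–OH is the only secondary alcohol. The C1 ketone is reduced only afterwards, under direction by the C3 hydroxyl, and the acetate, a final group, then protects C1–OH through the key step. Reducing first would leave two secondary alcohols to be told apart.

Six-membered ring, C5–C6 (indane numbering). In 14 the bond between C5 and the α-carbon of the C7 ketone is cut, giving epoxide 13: an ethyl ketone enolate opens a terminal epoxide at its CH2. This is preferred to a C4–C5 closure, which needs an umpolung coupling, and to a metathesis, which gives the wrong oxidation level at C4. The epoxide brings the C4 oxygen with it, and its configuration can be set from the neighbouring tertiary hydroxyl of vinyl diketone 12. The forward reactions must epoxidise the alkene face turned toward the carbinol and open at the terminal carbon.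

Vicinal difunctionalisation. Diketone 12 (through aldol 11) is cut at the bonds joining vinyl to C3 and the acyl carbon to C2 of the cyclopentanone, giving enone 8, vinylmagnesium bromide 9 and propanal 10. One operation creates both fusion stereocentres; their trans relationship, the later trans ring fusion, follows from anti attack of the electrophile on the enolate. Because the methyl already sits on the enone α-carbon, the acyl group must end up trans to vinyl. The forward reaction has to place vinyl on the face of the C4 hydroxyl, which calls for delivery by the alkoxide.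

Tertiary carbinol. Enone 8 carries the only stereocentre that is bought. Cutting its C4–isopropyl bond and transposing the oxygen pattern leads through diol 7 and silyl ether 6 to enone 4 and isopropylmagnesium chloride 5; 4 comes from commercial (R)-enone 1 and methylmagnesium bromide 2 via enol ether 3. A direct enantioselective isopropyl addition to an achiral ene-dione was rejected: it has an acidic CH2 between two carbonyls and no dependable asymmetric version. Instead the silyloxy stereocentre of 1 steers isopropyl to the opposite face and is then oxidised away, so its chirality passes to the tertiary carbinol.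

## Roads not taken

Alternative 1: The cut is the fusion bond C3a–C8a. Ph3PAuNTf2 would activate the alkyne of the ten-membered enynedione A1, and the enol carbon of its 2-methyl-1,3-diketone would add across the ring to the alkyne carbon beside the carbinol. This closes both rings at once and gives dienedione A2 with a C3a=C4 double bond.
- Merits: both rings and the quaternary carbon arise in one catalytic step, and A2 already holds the C6=C7 alkene and both carbonyls.
- Weak points: a ten-membered ring with an alkyne and a cis enone is itself a hard target. C8a would be controlled only by the remote C3 carbinol through a transannular transition state. The trans fusion and the C4 oxygen would have to come from hydroboration of a hindered alkene. Two ketones flanking C8a would each need reduction syn to the methyl and then differentiation.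
- Comparison: in ring construction this road is clearly shorter than the chosen plan, which needs nine steps from enone 8 to enone 24. The chosen plan sets against it a stereochemical relay from one hydroxyl through closely precedented reactions, a trans fusion fixed before any ring closes, and C1 and C4 oxygens in place and differentiated before the seven-membered ring exists.

Alternative 2: The cut is C3–C3a. CrCl2 with catalytic NiCl2 would turn cycloheptadienyl iodide A3 into an alkenylchromium species that adds to its tethered isopropyl ketone, closing the cyclopentane and forming the tertiary alcohol of A4.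
- Merits: this coupling tolerates acetates and silyl ethers and makes hindered tertiary allylic alcohols well, so as a single step it is probably more dependable than an oxidative ring expansion. The C8 acetate and C6=C7 alkene are already present, so no late inversion at C8 is needed.
- Weak points: the hard part, quaternary C8a with two oxygenated neighbours on a seven-membered ring, is moved into the synthesis of A3. The carbinol configuration depends on which face of a freely rotating ketone is attacked. A4 still lacks the C4 oxygen and the C3a hydrogen.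
- Comparison: the key step is more robust than step 14 here. The chosen plan answers with much shorter access to its key-step substrate and with a carbinol set in a cyclic, predictable addition (step 3).

Alternative 3: Two bonds are cut, C3a–C4 and C5–C6. [Rh(CO)2Cl]2 would open the bicyclic siloxy vinylcyclopropane A5 at the bond from its siloxy carbon to the ring CH and insert ethynyltrimethylsilane A7 to give cycloheptadiene A6.
- Merits: the seven-membered ring is assembled convergently and atom-economically in one catalytic step, with the C8 enol ether delivered directly.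
- Weak points: A6 is cis-fused and C3a has no neighbouring carbonyl for epimerisation, so the trans fusion of 28 is out of reach. Insertion regiochemistry beside a fully substituted cyclopropane carbon is uncertain. C4 carries silicon, not oxygen, and the alkenes (C4=C5, C7=C8) are not where the target needs one (C6=C7).
- Comparison: this is the shortest way to the carbocycle and beats the chosen plan in convergence. The chosen plan sets against it the correct ring fusion and a ring-expansion product 24 with every carbon and the alkene in final position.

Key step: step 14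

Assumption (chemistry): hydride adds to the C8 carbonyl of 24 anti to the angular methyl, as ketones beside a methyl-bearing quaternary fusion carbon normally do; the end game is written for that outcome.

## Route

Step 1
Reactants: 1 (R)-4-(tert-butyldimethylsilyloxy)cyclopent-2-en-1-one; 2 methylmagnesium bromide
Product: 3 (3R,4R)-4-(tert-butyldimethylsilyloxy)-3-methyl-1-(trimethylsilyloxy)cyclopent-1-ene
Conditions: MeMgBr, CuBr·SMe2 (10 mol%), Me3SiCl, DMPU, THF, −78 °C
Reagents that add atoms: chlorotrimethylsilane, C[Si](C)(C)Cl
Why: Copper-catalysed conjugate addition of a Grignard reagent with in situ silylation; methyl enters anti to the silyloxy group and trapping as the enol ether prevents β-elimination of that group. The new methyl-bearing centre is erased in step 2.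

Step 2
Reactants: 3 (3R,4R)-4-(tert-butyldimethylsilyloxy)-3-methyl-1-(trimethylsilyloxy)cyclopent-1-ene
Product: 4 (R)-4-(tert-butyldimethylsilyloxy)-3-methylcyclopent-2-en-1-one
Conditions: Pd(OAc)2 (10 mol%), O2 (1 atm), DMSO, rt
Reagents that add atoms: none
Why: Saegusa–Ito dehydrosilylation with O2 as terminal oxidant returns the enone, the position of the double bond being fixed by the enol ether; the silyloxy stereocentre is untouched.

Step 3
Reactants: 4 (R)-4-(tert-butyldimethylsilyloxy)-3-methylcyclopent-2-en-1-one; 5 isopropylmagnesium chloride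
Product: 6 (1R,4R)-4-(tert-butyldimethylsilyloxy)-1-isopropyl-3-methylcyclopent-2-en-1-ol
Conditions: iPrMgCl, CeCl3, THF, −78 °C
Reagents that add atoms: none
Why: Organocerium 1,2-addition to an enone (CeCl3 suppresses enolisation, reduction and 1,4-addition); the nucleophile approaches anti to the C4 silyloxy group, so the new tertiary hydroxyl is cis to it.

Step 4
Reactants: 6 (1R,4R)-4-(tert-butyldimethylsilyloxy)-1-isopropyl-3-methylcyclopent-2-en-1-ol
Product: 7 (1R,4R)-1-isopropyl-3-methylcyclopent-2-ene-1,4-diol
Conditions: Bu4NF, THF, 0 °C to rt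
Reagents that add atoms: none
Why: Fluoride cleavage of the secondary silyl ether; the tertiary allylic alcohol is stable under these non-acidic conditions.

Step 5
Reactants: 7 (1R,4R)-1-isopropyl-3-methylcyclopent-2-ene-1,4-diol
Product: 8 (R)-4-hydroxy-4-isopropyl-2-methylcyclopent-2-en-1-one
Conditions: MnO2, CH2Cl2, rt
Reagents that add atoms: none
Why: MnO2 oxidises only the secondary allylic alcohol; the temporary stereocentre disappears and its information now rests in the tertiary carbinol.

Step 6
Reactants: 8 (R)-4-hydroxy-4-isopropyl-2-methylcyclopent-2-en-1-one; 9 vinylmagnesium bromide; 10 propanal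
Product: 11 (2S,3R,4R)-4-hydroxy-2-(1-hydroxypropyl)-4-isopropyl-2-methyl-3-vinylcyclopentan-1-one (both carbinol epimers)
Conditions: vinylMgBr (3 equiv), THF, −78 to −40 °C; then EtCHO, −78 °C; aq NH4Cl
Reagents that add atoms: none
Why: Alkoxide-directed conjugate addition of a Grignard reagent to a 4-oxido enone: the magnesium alkoxide binds the reagent and delivers vinyl to C3 on the hydroxyl face, anti to isopropyl. The magnesium enolate then adds to propanal anti to vinyl (tandem 1,4-addition–aldol), setting the quaternary carbon with methyl cis to vinyl; the carbinol epimers converge in step 7.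

Step 7
Reactants: 11 (2S,3R,4R)-4-hydroxy-2-(1-hydroxypropyl)-4-isopropyl-2-methyl-3-vinylcyclopentan-1-one (both carbinol epimers)
Product: 12 (2S,3R,4R)-4-hydroxy-4-isopropyl-2-methyl-2-propanoyl-3-vinylcyclopentan-1-one
Conditions: Dess–Martin periodinane, NaHCO3, CH2Cl2, rt
Reagents that add atoms: none
Why: Dess–Martin oxidation of the secondary alcohol under buffered, non-basic conditions gives the non-enolisable 1,3-diketone without retro-aldol cleavage; the tertiary alcohol and the alkene are inert.

Step 8
Reactants: 12 (2S,3R,4R)-4-hydroxy-4-isopropyl-2-methyl-2-propanoyl-3-vinylcyclopentan-1-one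
Product: 13 (2S,3S,4R)-4-hydroxy-4-isopropyl-2-methyl-3-[(2R)-oxiran-2-yl]-2-propanoylcyclopentan-1-one
Conditions: VO(acac)2 (5 mol%), t-BuOOH, CH2Cl2, 0 °C to rt
Reagents that add atoms: tert-butyl hydroperoxide, CC(C)(C)OO
Why: Hydroxyl-directed vanadium-catalysed epoxidation of a homoallylic alcohol. With the vinyl CH2 eclipsing the ring C–H bond (minimum allylic strain) the vanadate ester on the cis tertiary hydroxyl reaches only the alkene face turned toward the carbinol carbon, which gives the (R)-oxirane.

Step 9
Reactants: 13 (2S,3S,4R)-4-hydroxy-4-isopropyl-2-methyl-3-[(2R)-oxiran-2-yl]-2-propanoylcyclopentan-1-one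
Product: 14 (3R,3aS,4S,7aR)-3,4-dihydroxy-3-isopropyl-6,7a-dimethyloctahydro-1H-indene-1,7-dione (C6 epimers)
Conditions: KN(SiMe3)2 (2.2 equiv), THF, −78 to 0 °C; aq NH4Cl
Reagents that add atoms: none
Why: Intramolecular alkylation of a ketone enolate by a terminal epoxide: after the alkoxide forms, the ethyl ketone enolate attacks the epoxide CH2 (6-endo mode at the primary carbon), closing the six-membered ring. The 5-exo mode would need a trans-fused bicyclo[3.3.0]octane and the cyclopentanone enolate has no unstrained cyclisation mode, so it only reverts. The trans side chains give the trans-hydrindane with the new hydroxyl equatorial (α).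

Step 10
Reactants: 14 (3R,3aS,4S,7aR)-3,4-dihydroxy-3-isopropyl-6,7a-dimethyloctahydro-1H-indene-1,7-dione (C6 epimers); 15 3,4-dimethoxybenzoyl chloride
Product: 16 (3R,3aS,4S,7aR)-3-hydroxy-3-isopropyl-6,7a-dimethyl-1,7-dioxooctahydro-1H-inden-4-yl 3,4-dimethoxybenzoate (C6 epimers)
Conditions: 3,4-(MeO)2C6H3COCl, Et3N, 4-dimethylaminopyridine (cat.), CH2Cl2, 0 °C to rt
Reagents that add atoms: none
Why: Nucleophile-catalysed acylation of the only secondary alcohol; the hindered tertiary alcohol does not react under these conditions.

Step 11
Reactants: 16 (3R,3aS,4S,7aR)-3-hydroxy-3-isopropyl-6,7a-dimethyl-1,7-dioxooctahydro-1H-inden-4-yl 3,4-dimethoxybenzoate (C6 epimers)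
Product: 17 (1S,3R,3aS,4S,7aR)-1,3-dihydroxy-3-isopropyl-6,7a-dimethyl-7-oxooctahydro-1H-inden-4-yl 3,4-dimethoxybenzoate (C6 epimers)
Conditions: Me4NBH(OAc)3, MeCN/AcOH, −30 °C
Reagents that add atoms: none
Why: Hydroxyl-directed reduction of a β-hydroxy ketone (Evans–Saksena type): the β tertiary hydroxyl at C3 exchanges onto boron and delivers hydride to the β face of the C1 carbonyl, giving the 1α-alcohol (1,3-trans diol). The C7 ketone lies out of reach of that hydroxyl, and triacetoxyborohydride does not reduce ketones without such assistance.

Step 12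
Reactants: 17 (1S,3R,3aS,4S,7aR)-1,3-dihydroxy-3-isopropyl-6,7a-dimethyl-7-oxooctahydro-1H-inden-4-yl 3,4-dimethoxybenzoate (C6 epimers); 18 acetic anhydride
Product: 19 (1S,3R,3aS,4S,7aR)-1-acetoxy-3-hydroxy-3-isopropyl-6,7a-dimethyl-7-oxooctahydro-1H-inden-4-yl 3,4-dimethoxybenzoate (C6 epimers)
Conditions: Ac2O, pyridine, 4-dimethylaminopyridine (cat.), 0 °C to rt
Reagents that add atoms: none
Why: Standard acetylation of the secondary alcohol; the tertiary alcohol is spared at room temperature. The β-acetoxy ketone cannot eliminate because C7a has no hydrogen.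

Step 13
Reactants: 19 (1S,3R,3aS,4S,7aR)-1-acetoxy-3-hydroxy-3-isopropyl-6,7a-dimethyl-7-oxooctahydro-1H-inden-4-yl 3,4-dimethoxybenzoate (C6 epimers)
Product: 20 (1S,3R,3aS,4S,7aR)-1-acetoxy-3-isopropyl-6,7a-dimethyl-3,7-bis(trimethylsilyloxy)-2,3,3a,4,5,7a-hexahydro-1H-inden-4-yl 3,4-dimethoxybenzoate
Conditions: Me3SiOTf, Et3N, CH2Cl2, 0 °C to rt
Reagents that add atoms: trimethylsilyl trifluoromethanesulfonate, C[Si](C)(C)OS(=O)(=O)C(F)(F)F
Why: Soft enolisation–silylation: the C7 ketone has a single α-hydrogen (on C6; C7a is quaternary), so only the tetrasubstituted enol ether can form and the C6 epimers converge. The tertiary hydroxyl is silylated in the same operation, and ketone silylation is much faster than that of the ester groups.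

Step 14
Reactants: 20 (1S,3R,3aS,4S,7aR)-1-acetoxy-3-isopropyl-6,7a-dimethyl-3,7-bis(trimethylsilyloxy)-2,3,3a,4,5,7a-hexahydro-1H-inden-4-yl 3,4-dimethoxybenzoate; 21 diiodomethane
Product: 24 (1S,3R,3aS,4S,8aR)-1-acetoxy-3-isopropyl-6,8a-dimethyl-8-oxo-3-(trimethylsilyloxy)-1,2,3,3a,4,5,8,8a-octahydroazulen-4-yl 3,4-dimethoxybenzoate, via siloxycyclopropane 22 (not isolated), via β-chloro ketone 23 (not isolated)
Conditions: Et2Zn, CH2I2, CH2Cl2, 0 °C to rt; FeCl3, DMF, 0 °C to rt; NaOAc, MeOH, reflux
Reagents that add atoms: none
Why: The zinc carbenoid EtZnCH2I (Furukawa variant of the Simmons–Smith reaction) adds CH2 across the electron-rich tetrasubstituted enol ether C6=C7 to give siloxycyclopropane 22 from either face. FeCl3 oxidises 22 by one electron; with loss of the silyl group the cyclopropoxy radical cleaves the internal bond between the methyl-bearing carbon and the oxygenated carbon, the bond that releases a tertiary radical and enlarges the ring. That β-keto radical takes chlorine from a second FeCl3 to give 23, and NaOAc removes HCl through the only acidic position, the inserted CH2, to give the conjugated 6-methyl enone 24. The closest known reaction is the FeCl3-mediated ring enlargement of 1-siloxybicyclo[n.1.0]alkanes to cycloalk-2-enones (Ito–Saegusa). No ring is closed for good: the three-membered ring made by carbene addition is opened again, and the net change is growth of the six-membered ring to seven by insertion of one CH between the carbonyl carbon and the methyl-bearing carbon. No stereocentre is created, since both cyclopropane centres become sp2 or carbonyl carbons. The site of insertion is secured by the single possible enol ether (C7a is quaternary), internal over external bond cleavage by the methyl group on C6, and chemoselectivity by the enol ether being the only nucleophilic alkene while the esters and the tertiary silyl ether are spectators.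

Step 15
Reactants: 24 (1S,3R,3aS,4S,8aR)-1-acetoxy-3-isopropyl-6,8a-dimethyl-8-oxo-3-(trimethylsilyloxy)-1,2,3,3a,4,5,8,8a-octahydroazulen-4-yl 3,4-dimethoxybenzoate
Product: 25 (1S,3R,3aS,4S,8S,8aS)-1-acetoxy-8-hydroxy-3-isopropyl-6,8a-dimethyl-3-(trimethylsilyloxy)-1,2,3,3a,4,5,8,8a-octahydroazulen-4-yl 3,4-dimethoxybenzoate
Conditions: NaBH4, CeCl3·7H2O, MeOH, −78 °C
Reagents that add atoms: none
Why: Luche 1,2-reduction of the enone; hydride should approach anti to the axial angular methyl on C8a (α face), as with ketones beside a methyl-bearing quaternary fusion carbon, giving the 8β-alcohol. The esters are not reduced at this temperature.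

Step 16
Reactants: 25 (1S,3R,3aS,4S,8S,8aS)-1-acetoxy-8-hydroxy-3-isopropyl-6,8a-dimethyl-3-(trimethylsilyloxy)-1,2,3,3a,4,5,8,8a-octahydroazulen-4-yl 3,4-dimethoxybenzoate; 26 acetic acid
Product: 27 (1S,3R,3aS,4S,8R,8aR)-1,8-diacetoxy-3-isopropyl-6,8a-dimethyl-3-(trimethylsilyloxy)-1,2,3,3a,4,5,8,8a-octahydroazulen-4-yl 3,4-dimethoxybenzoate
Conditions: PPh3, diisopropyl azodicarboxylate, AcOH, toluene, 0 °C to rt
Reagents that add atoms: none
Why: Mitsunobu esterification: acetate displaces the oxyphosphonium group by SN2 with inversion, entering on the open α face anti to the angular methyl; allylic activation offsets the neopentylic position. The tertiary silyl ether and the other esters are inert.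

Step 17
Reactants: 27 (1S,3R,3aS,4S,8R,8aR)-1,8-diacetoxy-3-isopropyl-6,8a-dimethyl-3-(trimethylsilyloxy)-1,2,3,3a,4,5,8,8a-octahydroazulen-4-yl 3,4-dimethoxybenzoate
Product: 28 (1S,3R,3aS,4S,8R,8aR)-1,8-diacetoxy-3-hydroxy-3-isopropyl-6,8a-dimethyl-1,2,3,3a,4,5,8,8a-octahydroazulen-4-yl 3,4-dimethoxybenzoate
Conditions: HF·pyridine, pyridine, THF, 0 °C
Reagents that add atoms: none
Why: Buffered fluoride cleavage of the tertiary trimethylsilyl ether; the conditions are too mild to ionise the allylic acetate or cleave the esters, and they release the target.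

## Compound list

1 | (R)-4-(tert-butyldimethylsilyloxy)cyclopent-2-en-1-one | O=C1C=C[C@H](O[Si](C)(C)C(C)(C)C)C1 | starting material
2 | methylmagnesium bromide | C[Mg]Br | starting material
3 | (3R,4R)-4-(tert-butyldimethylsilyloxy)-3-methyl-1-(trimethylsilyloxy)cyclopent-1-ene | C[C@@H]1C=C(O[Si](C)(C)C)C[C@H]1O[Si](C)(C)C(C)(C)C | intermediate
4 | (R)-4-(tert-butyldimethylsilyloxy)-3-methylcyclopent-2-en-1-one | O=C1C=C(C)[C@H](O[Si](C)(C)C(C)(C)C)C1 | intermediate
5 | isopropylmagnesium chloride | CC(C)[Mg]Cl | starting material
6 | (1R,4R)-4-(tert-butyldimethylsilyloxy)-1-isopropyl-3-methylcyclopent-2-en-1-ol | CC(C)[C@@]1(O)C=C(C)[C@H](O[Si](C)(C)C(C)(C)C)C1 | intermediate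
7 | (1R,4R)-1-isopropyl-3-methylcyclopent-2-ene-1,4-diol | CC(C)[C@@]1(O)C=C(C)[C@H](O)C1 | intermediate
8 | (R)-4-hydroxy-4-isopropyl-2-methylcyclopent-2-en-1-one | CC(C)[C@@]1(O)C=C(C)C(=O)C1 | intermediate
9 | vinylmagnesium bromide | C=C[Mg]Br | starting material
10 | propanal | CCC=O | starting material
11 | (2S,3R,4R)-4-hydroxy-2-(1-hydroxypropyl)-4-isopropyl-2-methyl-3-vinylcyclopentan-1-one (both carbinol epimers) | CCC(O)[C@]1(C)[C@@H](C=C)[C@](O)(C(C)C)CC1=O | intermediate
12 | (2S,3R,4R)-4-hydroxy-4-isopropyl-2-methyl-2-propanoyl-3-vinylcyclopentan-1-one | CCC(=O)[C@]1(C)[C@@H](C=C)[C@](O)(C(C)C)CC1=O | intermediate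
13 | (2S,3S,4R)-4-hydroxy-4-isopropyl-2-methyl-3-[(2R)-oxiran-2-yl]-2-propanoylcyclopentan-1-one | CCC(=O)[C@]1(C)[C@@H]([C@@H]2CO2)[C@](O)(C(C)C)CC1=O | intermediate
14 | (3R,3aS,4S,7aR)-3,4-dihydroxy-3-isopropyl-6,7a-dimethyloctahydro-1H-indene-1,7-dione (C6 epimers) | O[C@H]1CC(C)C(=O)[C@@]2(C)C(=O)C[C@@](O)(C(C)C)[C@H]12 | intermediate
15 | 3,4-dimethoxybenzoyl chloride | COc1ccc(C(Cl)=O)cc1OC | starting material
16 | (3R,3aS,4S,7aR)-3-hydroxy-3-isopropyl-6,7a-dimethyl-1,7-dioxooctahydro-1H-inden-4-yl 3,4-dimethoxybenzoate (C6 epimers) | COc1ccc(C(=O)O[C@H]2CC(C)C(=O)[C@@]3(C)C(=O)C[C@@](O)(C(C)C)[C@H]23)cc1OC | intermediate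
17 | (1S,3R,3aS,4S,7aR)-1,3-dihydroxy-3-isopropyl-6,7a-dimethyl-7-oxooctahydro-1H-inden-4-yl 3,4-dimethoxybenzoate (C6 epimers) | COc1ccc(C(=O)O[C@H]2CC(C)C(=O)[C@@]3(C)[C@@H](O)C[C@@](O)(C(C)C)[C@H]23)cc1OC | intermediate
18 | acetic anhydride | CC(=O)OC(C)=O | starting material
19 | (1S,3R,3aS,4S,7aR)-1-acetoxy-3-hydroxy-3-isopropyl-6,7a-dimethyl-7-oxooctahydro-1H-inden-4-yl 3,4-dimethoxybenzoate (C6 epimers) | COc1ccc(C(=O)O[C@H]2CC(C)C(=O)[C@@]3(C)[C@@H](OC(C)=O)C[C@@](O)(C(C)C)[C@H]23)cc1OC | intermediate
20 | (1S,3R,3aS,4S,7aR)-1-acetoxy-3-isopropyl-6,7a-dimethyl-3,7-bis(trimethylsilyloxy)-2,3,3a,4,5,7a-hexahydro-1H-inden-4-yl 3,4-dimethoxybenzoate | COc1ccc(C(=O)O[C@H]2CC(C)=C(O[Si](C)(C)C)[C@@]3(C)[C@@H](OC(C)=O)C[C@@](O[Si](C)(C)C)(C(C)C)[C@H]23)cc1OC | intermediate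
21 | diiodomethane | ICI | starting material
22 | siloxycyclopropane: 20 with a CH2 bridge across its enol ether carbons C6 and C7 (both faces) | COc1ccc(C(=O)O[C@H]2CC3(C)CC3(O[Si](C)(C)C)[C@@]4(C)[C@@H](OC(C)=O)C[C@@](O[Si](C)(C)C)(C(C)C)[C@H]24)cc1OC | intermediate (not isolated)
23 | β-chloro ketone: (1S,3R,3aS,4S,8aR)-1-acetoxy-6-chloro-3-isopropyl-6,8a-dimethyl-8-oxo-3-(trimethylsilyloxy)decahydroazulen-4-yl 3,4-dimethoxybenzoate (C6 epimers) | COc1ccc(C(=O)O[C@H]2CC(C)(Cl)CC(=O)[C@@]3(C)[C@@H](OC(C)=O)C[C@@](O[Si](C)(C)C)(C(C)C)[C@H]23)cc1OC | intermediate (not isolated)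
24 | (1S,3R,3aS,4S,8aR)-1-acetoxy-3-isopropyl-6,8a-dimethyl-8-oxo-3-(trimethylsilyloxy)-1,2,3,3a,4,5,8,8a-octahydroazulen-4-yl 3,4-dimethoxybenzoate | COc1ccc(C(=O)O[C@H]2CC(C)=CC(=O)[C@@]3(C)[C@@H](OC(C)=O)C[C@@](O[Si](C)(C)C)(C(C)C)[C@H]23)cc1OC | intermediate
25 | (1S,3R,3aS,4S,8S,8aS)-1-acetoxy-8-hydroxy-3-isopropyl-6,8a-dimethyl-3-(trimethylsilyloxy)-1,2,3,3a,4,5,8,8a-octahydroazulen-4-yl 3,4-dimethoxybenzoate | COc1ccc(C(=O)O[C@H]2CC(C)=C[C@H](O)[C@@]3(C)[C@@H](OC(C)=O)C[C@@](O[Si](C)(C)C)(C(C)C)[C@H]23)cc1OC | intermediate
26 | acetic acid | CC(=O)O | starting material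
27 | (1S,3R,3aS,4S,8R,8aR)-1,8-diacetoxy-3-isopropyl-6,8a-dimethyl-3-(trimethylsilyloxy)-1,2,3,3a,4,5,8,8a-octahydroazulen-4-yl 3,4-dimethoxybenzoate | COc1ccc(C(=O)O[C@H]2CC(C)=C[C@@H](OC(C)=O)[C@@]3(C)[C@@H](OC(C)=O)C[C@@](O[Si](C)(C)C)(C(C)C)[C@H]23)cc1OC | intermediate
28 | (1S,3R,3aS,4S,8R,8aR)-1,8-diacetoxy-3-hydroxy-3-isopropyl-6,8a-dimethyl-1,2,3,3a,4,5,8,8a-octahydroazulen-4-yl 3,4-dimethoxybenzoate | COc1ccc(C(=O)O[C@H]2CC(C)=C[C@@H](OC(C)=O)[C@@]3(C)[C@@H](OC(C)=O)C[C@@](O)(C(C)C)[C@H]23)cc1OC | target

## Step count and least certain steps

Total: 17 steps. Longest linear sequence: 17 steps (1 to 28); the route is linear.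

Step 14 (key step). Most likely failures are incomplete cyclopropanation of the hindered tetrasubstituted enol ether with zinc-halide-induced reversion to ketone 19, and, once the enone exists, loss of the C4 aroyloxy group by vinylogous β-elimination through the extended enolate during the acetate treatment. Fallback: from 20, dibromocarbene generated under neutral conditions (PhHgCBr3, benzene, 80 °C) should give the dibromocyclopropane F1. Heated in toluene with pyridine, it should open at the internal bond by an electrocyclic path with loss of the silyl group to the 7-bromo enone F2. Hydrodebromination with Bu3SnH and catalytic Pd(PPh3)4 returns to 24.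

Step 6. The uncertain points are competing 1,2-addition of the Grignard reagent to the carbonyl and insufficient facial control if delivery by the alkoxide is not dominant. Fallback: from 8, dimethyl(ethynyl)aluminium (Me2AlC≡CH, from HC≡CMgBr and Me2AlCl) is used, a reagent class known to transfer its alkynyl group to 4-hydroxycyclopentenones only through the aluminium alkoxide and therefore cis to oxygen. Trapping the aluminium enolate with propanal should give the ethynyl aldol F3. Semihydrogenation (H2, Pd/CaCO3 poisoned with Pb(OAc)2, quinoline) returns to 11.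

Step 9. Possible failures are retro-Claisen fragmentation of the non-enolisable 1,3-diketone under strongly basic conditions, sluggish epoxide opening by the enolate, and opening by the tertiary alkoxide instead. Fallback: the cyclopentanone is removed before ring closure. From 13, hydroxyl-directed reduction (Me4NBH(OAc)3) should give the epoxy hydroxy ketone F4, and Et3SiCl/imidazole its triethylsilyl ether F5. Base-mediated cyclisation of this single ketone gives the silylated hydrindanone F6, acylation with 15 gives the ester F7, and HF·pyridine returns to 17.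

Step 11. Risks are a second, hydroxyl-directed reduction of the C7 ketone by the newly formed C1 hydroxyl, and slow hydride delivery past the angular methyl allowing undirected attack from the α face. Fallback: from 16, undirected reduction of the more reactive cyclopentanone with LiAlH(OtBu)3 at low temperature should give the 1β-alcohol F8. Mitsunobu reaction with acetic acid inverts it (as in the 17β to 17α inversion of steroid alcohols) and returns to 19.

Steps 15 and 16. Risks are poor facial selectivity in the hydride addition, and in the Mitsunobu step ionisation of the activated neopentylic allylic alcohol, leading to elimination to a diene or allylic transposition instead of clean inversion. Fallback: from 24, reagent-controlled reduction with (S)-2-methyl-CBS-oxazaborolidine [(S)-1-methyl-3,3-diphenyltetrahydro-1H,3H-pyrrolo[1,2-c][1,3,2]oxazaborole] and catecholborane, the quaternary carbon acting as the large group, should give the 8α-alcohol F9. Acetylation with retention (Ac2O, pyridine) returns to 27.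

## Further compounds

F1 | step 14 | dibromocyclopropane: 20 with a CBr2 bridge across C6 and C7 | COc1ccc(C(=O)O[C@H]2CC3(C)C(Br)(Br)C3(O[Si](C)(C)C)[C@@]4(C)[C@@H](OC(C)=O)C[C@@](O[Si](C)(C)C)(C(C)C)[C@H]24)cc1OC
F2 | step 14 | 7-bromo enone: 24 with bromine on C7 | COc1ccc(C(=O)O[C@H]2CC(C)=C(Br)C(=O)[C@@]3(C)[C@@H](OC(C)=O)C[C@@](O[Si](C)(C)C)(C(C)C)[C@H]23)cc1OC
F3 | step 6 | ethynyl aldol: 11 with ethynyl in place of vinyl | CCC(O)[C@]1(C)[C@@H](C#C)[C@](O)(C(C)C)CC1=O
F4 | step 9 | epoxy hydroxy ketone: 13 with the ring ketone reduced to the α-alcohol | CCC(=O)[C@]1(C)[C@@H]([C@@H]2CO2)[C@](O)(C(C)C)C[C@@H]1O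
F5 | step 9 | triethylsilyl ether of F4 | CCC(=O)[C@]1(C)[C@@H]([C@@H]2CO2)[C@](O)(C(C)C)C[C@@H]1O[Si](CC)(CC)CC
F6 | step 9 | silylated hydrindanone: 1α-triethylsilyloxy-3,4-dihydroxy-3-isopropyl-6,7a-dimethyloctahydroinden-7-one | O[C@H]1CC(C)C(=O)[C@@]2(C)[C@@H](O[Si](CC)(CC)CC)C[C@@](O)(C(C)C)[C@H]12
F7 | step 9 | 3,4-dimethoxybenzoate of F6 at the C4 hydroxyl | COc1ccc(C(=O)O[C@H]2CC(C)C(=O)[C@@]3(C)[C@@H](O[Si](CC)(CC)CC)C[C@@](O)(C(C)C)[C@H]23)cc1OC
F8 | step 11 | 1β-alcohol: C1 epimer of 17 | COc1ccc(C(=O)O[C@H]2CC(C)C(=O)[C@@]3(C)[C@H](O)C[C@@](O)(C(C)C)[C@H]23)cc1OC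
F9 | step 16 | 8α-alcohol: C8 epimer of 25 | COc1ccc(C(=O)O[C@H]2CC(C)=C[C@@H](O)[C@@]3(C)[C@@H](OC(C)=O)C[C@@](O[Si](C)(C)C)(C(C)C)[C@H]23)cc1OC
A1 | alternative 1 | ten-membered enynedione | CC1C(=O)/C=C(C)\CC#C[C@](O[Si](CC)(CC)CC)(C(C)C)CC1=O
A2 | alternative 1 | hydroazulenedione with ring-fusion alkene | C1C(C)=CC(=O)[C@@]2(C)C(=O)C[C@@](O[Si](CC)(CC)CC)(C(C)C)C2=C1
A3 | alternative 2 | cycloheptadienyl iodide with tethered isopropyl ketone | IC1=CCC(C)=C[C@@H](OC(C)=O)[C@@]1(C)[C@@H](O[Si](C)(C)C(C)(C)C)CC(=O)C(C)C
A4 | alternative 2 | bicyclic tertiary allylic alcohol | C2CC(C)=C[C@@H](OC(C)=O)[C@@]3(C)[C@@H](O[Si](C)(C)C(C)(C)C)C[C@@](O)(C(C)C)C3=2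
A5 | alternative 3 | bicyclic siloxy vinylcyclopropane | C/C=C/C1(O[Si](C)(C)C(C)(C)C)[C@@]2(C)[C@@H](OC(C)=O)C[C@@](O)(C(C)C)[C@@H]12
A6 | alternative 3 | cis-fused hydroazulene silyl enol ether with vinylsilane | C[Si](C)(C)C2=C[C@H](C)C=C(O[Si](C)(C)C(C)(C)C)[C@@]3(C)[C@@H](OC(C)=O)C[C@@](O)(C(C)C)[C@@H]23
A7 | alternative 3 | ethynyltrimethylsilane | C#C[Si](C)(C)C
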